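**Plan**

Numbering: decalin C1–C8a as in the target; pentadienoic acid chain C1''–C5'' (C5'' on C1); butenyl C1'–C4' (C2' on C2).

1. Retrosynthesis: remove the sulfate, then cut C5''=C4'' (vinylogous HWE) to the C1 aldehyde 17; cut C1–C2 of ring A by reversing a 1,3 O-to-C shift, which leads to the eight-membered cyclic allyl vinyl ether 15 (ring O–C5''–C1–C8a–C4a–C4–C3–C2); then cut the enol ether C=C (metathesis), the O–vinyl bond, C2–C3 (tiglic aldehyde), C4=C3 (iodo-olefination) and ring B (Diels–Alder).
2. Forward: ring B first, then the C8 methyl and C7 oxygen, then the side arm, then the eight-membered 2H-oxocine ring; ring A is formed last, by contraction of the oxocine (8 to 6) with O and C5'' leaving the ring as the formyl group.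
3. Enabling feature: C2 is doubly allylic (between C3=C4 and the butenyl C=C) and C1 is the α-carbon of the latent C5'' aldehyde. The C1–C2 bond is therefore the union of a pentadienyl cation and an enolate, which can first be tied together through oxygen.
4. Stereochemistry: C4a/C8a from the catalytic endo Diels–Alder; C8 by anti enolate methylation; C7 by equatorial hydride delivery; C2 from the carbinol set in the Cr/Ni coupling and carried over with retention; C1 in the ring contraction (Z-enolate, A(1,3) strain).
5. Alkene geometry: butenyl from tiglic aldehyde, C3=C4 from the Z-iodoalkene, the diene from the HWE reaction.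

Key step: step 11

Assumption: the facial sense of the oxazaborolidinium-catalysed cycloaddition (step 3) and of the ligand-controlled Cr/Ni coupling (step 8) is set by choosing the catalyst or ligand antipode that gives the configuration drawn; both antipodes are available.

**Route**

Step 1
Reactants: 1 prop-2-enal; 2 1-(triphenyl-λ5-phosphanylidene)propan-2-one
Product: 3 (3E)-hexa-3,5-dien-2-one
Conditions: CH2Cl2, 25 °C; used cold and without delay
Reagents that add atoms: none
Why: Wittig olefination with a stabilised ylide should give the (E)-enone; no stereocentre is formed.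

Step 2
Reactants: 3 (3E)-hexa-3,5-dien-2-one
Product: 4 (3E)-2-[(triisopropylsilyl)oxy]hexa-1,3,5-triene
Conditions: i-Pr3SiOTf, Et3N, Et2O, 0 °C
Reagents that add atoms: triisopropylsilyl trifluoromethanesulfonate CC(C)[Si](C(C)C)(C(C)C)OS(=O)(=O)C(F)(F)F
Why: Silyl enol ether formation by soft enolisation; the methyl group is the only enolisable position, so the 2-silyloxy triene should form regiospecifically.

Step 3
Reactants: 4 (3E)-2-[(triisopropylsilyl)oxy]hexa-1,3,5-triene; 1 prop-2-enal
Product: 5 (1S,2R)-4-[(triisopropylsilyl)oxy]-2-vinylcyclohex-3-ene-1-carbaldehyde (formyl and vinyl cis)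
Conditions: (S)-2-(o-tolyl)-CBS-oxazaborolidine·HNTf2 (20 mol %), acrolein (3 equiv), CH2Cl2, −78 °C
Reagents that add atoms: none
Why: Catalytic enantioselective Diels–Alder reaction: the CH2 terminus next to the silyloxy carbon bonds to the β-carbon of the activated enal ("para" to OSi, vinyl "ortho" to CHO), endo addition to the (E)-diene places formyl and vinyl cis (future C4a and C8a), and the chiral oxazaborolidinium ion selects the enal face.

Step 4
Reactants: 5 (1S,2R)-4-[(triisopropylsilyl)oxy]-2-vinylcyclohex-3-ene-1-carbaldehyde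
Product: 6 triisopropyl({cis-4-[(1Z)-2-iodoprop-1-en-1-yl]-3-vinylcyclohex-1-en-1-yl}oxy)silane
Conditions: EtPPh3I, n-BuLi, THF, 25 °C; I2, −78 °C; NaN(SiMe3)2, −20 °C; then 5, −78 °C
Reagents that add atoms: ethyltriphenylphosphonium iodide CC[P+](c1ccccc1)(c1ccccc1)c1ccccc1.[I-]; iodine II
Why: Stork–Zhao-type Wittig iodo-olefination is Z-selective (iodine cis to the ring carbon) and at −78 °C should leave the epimerisable formyl-bearing centre untouched.

Step 5
Reactants: 6 triisopropyl({cis-4-[(1Z)-2-iodoprop-1-en-1-yl]-3-vinylcyclohex-1-en-1-yl}oxy)silane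
Product: 8 4-[(1Z)-2-iodoprop-1-en-1-yl]-2-methyl-3-vinylcyclohexan-1-one (2,3-trans and 3,4-cis), via tris(dimethylamino)sulfonium enolate 7 (not isolated)
Conditions: (Me2N)3S+ Me3SiF2− (TASF), MeI (5 equiv), THF, −78 to −30 °C
Reagents that add atoms: iodomethane CI
Why: Regiospecific enolate alkylation: fluoride releases the enolate exactly where the Diels–Alder reaction left the enol ether, and methyl iodide should attack anti to the neighbouring vinyl-bearing carbon (2,3-trans), setting C8.

Step 6
Reactants: 8 4-[(1Z)-2-iodoprop-1-en-1-yl]-2-methyl-3-vinylcyclohexan-1-one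
Product: 9 4-[(1Z)-2-iodoprop-1-en-1-yl]-2-methyl-3-vinylcyclohexan-1-ol (1,2-cis; 2,3-trans; 3,4-cis)
Conditions: LiBH(s-Bu)3, THF, −78 °C; then H2O
Reagents that add atoms: none
Why: Bulky hydride reduction: in the chair with methyl and vinyl equatorial the hydride should come from the equatorial direction and give the axial alcohol cis to the methyl group, setting C7.

Step 7
Reactants: 9 4-[(1Z)-2-iodoprop-1-en-1-yl]-2-methyl-3-vinylcyclohexan-1-ol
Product: 10 tert-butyl({4-[(1Z)-2-iodoprop-1-en-1-yl]-2-methyl-3-vinylcyclohexyl}oxy)dimethylsilane (configuration as in 9)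
Conditions: t-BuMe2SiOTf, 2,6-lutidine, CH2Cl2, −78 to 0 °C
Reagents that add atoms: tert-butyldimethylsilyl trifluoromethanesulfonate CC(C)(C)[Si](C)(C)OS(=O)(=O)C(F)(F)F
Why: Silyl protection; the silyl triflate is reactive enough for the hindered axial alcohol.

Step 8
Reactants: 10 tert-butyl({4-[(1Z)-2-iodoprop-1-en-1-yl]-2-methyl-3-vinylcyclohexyl}oxy)dimethylsilane; 11 (2E)-2-methylbut-2-enal
Product: 13 (2E,4R,5Z)-6-[4-(tert-butyldimethylsilyloxy)-3-methyl-2-vinylcyclohexyl]-3,5-dimethylhexa-2,5-dien-4-ol, via alkenylchromium dichloride 12 (not isolated)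
Conditions: CrCl2 (4 equiv), NiCl2 (2 mol %), Kishi-type oxazoline–sulfonamide ligand (4.4 equiv), Et3N (4.4 equiv), THF, 25 °C; aqueous work-up, ligand recovered
Reagents that add atoms: none
Why: Asymmetric Nozaki–Hiyama–Kishi coupling: the alkenylchromium species forms with retention of the Z geometry and the chiral ligand should direct 1,2-addition to the enal to give the (R)-carbinol (future C2).

Step 9
Reactants: 13 (2E,4R,5Z)-6-[4-(tert-butyldimethylsilyloxy)-3-methyl-2-vinylcyclohexyl]-3,5-dimethylhexa-2,5-dien-4-ol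
Product: 14 vinyl ether of 13 (O-vinyl on the carbinol oxygen)
Conditions: Hg(OAc)2 (0.3 equiv), ethyl vinyl ether (solvent), reflux (33 °C)
Reagents that add atoms: ethyl vinyl ether C=COCC
Why: Mercury-catalysed transetherification (vinyl transfer) should give the allyl vinyl ether at a temperature well below that of a thermal Claisen rearrangement; the carbinol centre is not touched.

Step 10
Reactants: 14 vinyl ether of 13
Product: 15 cis-fused cyclohexano-2H-oxocine (ring O–C5''H=C1H–C8a–C4a–C4H=C3(Me)–C2H(butenyl); both ring alkenes Z; C7 OTBS; C8 Me)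
Conditions: second-generation Grubbs catalyst RuCl2(=CHPh)(PCy3)(H2IMes) (10 mol %), CH2Cl2 (2 mM), 40 °C
Reagents that add atoms: none
Why: Ring-closing enol ether–olefin metathesis: the catalyst should load on the monosubstituted vinyl group and close onto the vinyl ether; the cis-1,2-disubstituted ring B and the Z-trisubstituted alkene preorganise the eight-membered ring, and the trisubstituted alkenes stay out.

Step 11
Reactants: 15 cis-fused cyclohexano-2H-oxocine
Product: 17 2-[(2E)-but-2-en-2-yl]-7-(tert-butyldimethylsilyloxy)-3,8-dimethyl-1,2,4a,5,6,7,8,8a-octahydronaphthalene-1-carbaldehyde (target configuration), via aluminium enolate dienyl cation ion pair 16 (not isolated)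
Conditions: EtAlCl2 (1.2 equiv), CH2Cl2–hexane, −78 °C; aqueous Rochelle salt
Reagents that add atoms: none
Why: Proposed new method: EtAlCl2 binds the ring oxygen and the doubly allylic C2–O bond ionises to a contact ion pair of a pentadienyl cation (C4–C3–C2–C2'–C3') and the (Z)-aluminium enolate of the C5'' aldehyde, which recombines at carbon (C1 to C2) because only that collapse is irreversible. The closest known reaction type is the Lewis-acid-mediated [1,3] O-to-C ring contraction of 2,5-dihydrooxepins to cyclopentenecarbaldehydes (a Petasis–Ferrier-like shift), here one ring size larger. Ring A closes transannularly in a 6-(enolexo) mode onto C2 (endo to the C3=C4 unit, exo to the butenyl unit), and the eight-membered ring loses O and C5'', which become the formyl group. C2 is controlled by the carbinol centre from step 8, since the enolate stays on the face from which oxygen leaves and the shift is suprafacial with retention. C1 is controlled by the ring-fixed (Z)-enolate and A(1,3) strain: H-8a eclipses the enolate C=C, so the formyl group ends trans to C8. The step needs attack at C2 (six-membered ring) and not at C3' (eight-membered carbocycle, the formal [3,3] product), and no rotation about C2–C3 before collapse; the two-atom C8a–C4a tether that holds C1 over C2, the low temperature and the non-polar medium are relied on for this.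

Step 12
Reactants: 17 decalin carbaldehyde; 18 ethyl (2E)-4-(diethoxyphosphoryl)but-2-enoate
Product: 19 ethyl (2E,4E)-5-[2-[(2E)-but-2-en-2-yl]-7-(tert-butyldimethylsilyloxy)-3,8-dimethyl-1,2,4a,5,6,7,8,8a-octahydronaphthalen-1-yl]penta-2,4-dienoate
Conditions: 18, LiN(SiMe3)2, THF, −78 °C; then 17, −78 to 0 °C
Reagents that add atoms: none
Why: Vinylogous Horner–Wadsworth–Emmons olefination should give the (2E,4E)-dienoate; the pre-formed lithium phosphonate adds faster than it enolises the α-branched aldehyde, so C1 is kept.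

Step 13
Reactants: 19 silyl-protected ethyl dienoate
Product: 20 ethyl (2E,4E)-5-[2-[(2E)-but-2-en-2-yl]-7-hydroxy-3,8-dimethyl-1,2,4a,5,6,7,8,8a-octahydronaphthalen-1-yl]penta-2,4-dienoate
Conditions: Bu4NF (3 equiv), AcOH (3 equiv), THF, 25–40 °C
Reagents that add atoms: none
Why: Fluoride desilylation; buffering with acetic acid should protect the dienoate and the C1 centre from base.

Step 14
Reactants: 20 hydroxy ethyl dienoate
Product: 21 pyridinium salt of the C7 sulfate monoester of 20
Conditions: SO3·pyridine (5 equiv), pyridine, 40 °C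
Reagents that add atoms: sulfur trioxide pyridine complex O=S(=O)([O-])[n+]1ccccc1
Why: O-Sulfation of the secondary alcohol with the SO3–pyridine complex; the C–O bond is not broken, so C7 is retained.

Step 15
Reactants: 21 pyridinium sulfate ethyl ester
Product: 23 (2E,4E)-5-[(1S,2R,4aS,7S,8R,8aR)-2-[(2E)-but-2-en-2-yl]-3,8-dimethyl-7-(sulfooxy)-1,2,4a,5,6,7,8,8a-octahydronaphthalen-1-yl]penta-2,4-dienoic acid, via dilithium carboxylate sulfate salt 22 (not isolated)
Conditions: LiOH (4 equiv), THF/H2O 3:1, 25 °C; then 1 M HCl, 0 °C, to pH 2, rapid extraction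
Reagents that add atoms: lithium hydroxide [Li+].[OH-]
Why: Ester saponification (the sulfate monoester anion resists hydroxide) followed by cold protonation should give the free acid without touching any stereocentre.

**Compound list**

1 | prop-2-enal (acrolein) | C=CC=O | starting material
2 | 1-(triphenyl-λ5-phosphanylidene)propan-2-one | CC(=O)C=P(c1ccccc1)(c1ccccc1)c1ccccc1 | starting material
3 | (3E)-hexa-3,5-dien-2-one | CC(=O)/C=C/C=C | intermediate
4 | (3E)-2-[(triisopropylsilyl)oxy]hexa-1,3,5-triene | C=C(O[Si](C(C)C)(C(C)C)C(C)C)/C=C/C=C | intermediate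
5 | (1S,2R)-4-[(triisopropylsilyl)oxy]-2-vinylcyclohex-3-ene-1-carbaldehyde | O=C[C@H]1CCC(O[Si](C(C)C)(C(C)C)C(C)C)=C[C@H]1C=C | intermediate
6 | triisopropyl({cis-4-[(1Z)-2-iodoprop-1-en-1-yl]-3-vinylcyclohex-1-en-1-yl}oxy)silane | C/C(I)=C/[C@H]1CCC(O[Si](C(C)C)(C(C)C)C(C)C)=C[C@H]1C=C | intermediate
7 | tris(dimethylamino)sulfonium enolate of 8 (not isolated) | C/C(I)=C/[C@H]1CCC([O-])=C[C@H]1C=C.CN(C)[S+](N(C)C)N(C)C | intermediate
8 | 4-[(1Z)-2-iodoprop-1-en-1-yl]-2-methyl-3-vinylcyclohexan-1-one, 2,3-trans, 3,4-cis | C/C(I)=C/[C@H]1CCC(=O)[C@H](C)[C@H]1C=C | intermediate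
9 | 4-[(1Z)-2-iodoprop-1-en-1-yl]-2-methyl-3-vinylcyclohexan-1-ol, 1,2-cis, 2,3-trans, 3,4-cis | C/C(I)=C/[C@H]1CC[C@H](O)[C@H](C)[C@H]1C=C | intermediate
10 | tert-butyldimethylsilyl ether of 9 | C/C(I)=C/[C@H]1CC[C@H](O[Si](C)(C)C(C)(C)C)[C@H](C)[C@H]1C=C | intermediate
11 | (2E)-2-methylbut-2-enal (tiglic aldehyde) | C/C=C(\C)C=O | starting material
12 | alkenylchromium dichloride from 10 (not isolated) | C/C([Cr](Cl)Cl)=C/[C@H]1CC[C@H](O[Si](C)(C)C(C)(C)C)[C@H](C)[C@H]1C=C | intermediate
13 | (2E,4R,5Z)-6-[4-(tert-butyldimethylsilyloxy)-3-methyl-2-vinylcyclohexyl]-3,5-dimethylhexa-2,5-dien-4-ol | C/C=C(\C)[C@@H](O)/C(C)=C\[C@H]1CC[C@H](O[Si](C)(C)C(C)(C)C)[C@H](C)[C@H]1C=C | intermediate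
14 | vinyl ether of 13 | C/C=C(\C)[C@@H](OC=C)/C(C)=C\[C@H]1CC[C@H](O[Si](C)(C)C(C)(C)C)[C@H](C)[C@H]1C=C | intermediate
15 | cis-fused cyclohexano-2H-oxocine (ring O–C5''=C1–C8a–C4a–C4=C3–C2, both ring alkenes Z, butenyl on C2) | C/C=C(\C)[C@@H]1/C(C)=C\[C@H]2CC[C@H](O[Si](C)(C)C(C)(C)C)[C@H](C)[C@H]2/C=C\O1 | intermediate
16 | ring-opened aluminium enolate / dienyl cation ion pair (not isolated) | C/C=C(\C)[CH+]/C(C)=C\[C@H]1CC[C@H](O[Si](C)(C)C(C)(C)C)[C@H](C)[C@H]1/C=C\O[Al-](Cl)(Cl)CC | intermediate
17 | 2-[(2E)-but-2-en-2-yl]-7-(tert-butyldimethylsilyloxy)-3,8-dimethyl-1,2,4a,5,6,7,8,8a-octahydronaphthalene-1-carbaldehyde, target configuration | C/C=C(\C)[C@@H]1C(C)=C[C@H]2CC[C@H](O[Si](C)(C)C(C)(C)C)[C@H](C)[C@H]2[C@@H]1C=O | intermediate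
18 | ethyl (2E)-4-(diethoxyphosphoryl)but-2-enoate | CCOC(=O)/C=C/CP(=O)(OCC)OCC | starting material
19 | ethyl (2E,4E)-dienoate, C7 silyl ether | C/C=C(\C)[C@@H]1C(C)=C[C@H]2CC[C@H](O[Si](C)(C)C(C)(C)C)[C@H](C)[C@H]2[C@@H]1/C=C/C=C/C(=O)OCC | intermediate
20 | ethyl (2E,4E)-dienoate, C7 alcohol | C/C=C(\C)[C@@H]1C(C)=C[C@H]2CC[C@H](O)[C@H](C)[C@H]2[C@@H]1/C=C/C=C/C(=O)OCC | intermediate
21 | ethyl (2E,4E)-dienoate, C7 sulfate, pyridinium salt | C/C=C(\C)[C@@H]1C(C)=C[C@H]2CC[C@H](OS(=O)(=O)[O-])[C@H](C)[C@H]2[C@@H]1/C=C/C=C/C(=O)OCC.c1cc[nH+]cc1 | intermediate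
22 | dilithium carboxylate sulfate salt (not isolated) | C/C=C(\C)[C@@H]1C(C)=C[C@H]2CC[C@H](OS(=O)(=O)[O-])[C@H](C)[C@H]2[C@@H]1/C=C/C=C/C(=O)[O-].[Li+].[Li+] | intermediate
23 | (2E,4E)-5-[(1S,2R,4aS,7S,8R,8aR)-2-[(2E)-but-2-en-2-yl]-3,8-dimethyl-7-(sulfooxy)-1,2,4a,5,6,7,8,8a-octahydronaphthalen-1-yl]penta-2,4-dienoic acid | C/C=C(\C)[C@@H]1C(C)=C[C@H]2CC[C@H](OS(=O)(=O)O)[C@H](C)[C@H]2[C@@H]1/C=C/C=C/C(=O)O | target

**Step count and risks**

Total: 15 steps. Longest linear sequence: 15 steps (1 to 23); 2, 11 and 18 are commercial.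

Steps most likely to fail:

1. Step 11 (proposed new method). The C2 configuration may be lost by rotation about C2–C3 inside the ion pair before collapse; the transition state that leads to the C2 epimer is the less strained one, because the natural configuration needs the butenyl group on the inner side of the allyl cation. Recombination at C3' is a second risk. Fallback with known chemistry, from 13 back to 17: the carbinol is converted into the methyl carbonate F1 (ClCO2Me, pyridine); the vinyl group is hydroborated and oxidised (9-BBN, then NaBO3) to the primary alcohol F2; Dess–Martin oxidation gives the aldehyde F3; Pd(PPh3)4 with catalytic pyrrolidine in DMSO then closes ring A directly by the enamine / zerovalent-palladium Tsuji–Trost α-allylation (ionisation with inversion, enamine attack anti to palladium, net retention at C2) and should give 17.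

2. Step 10. Closure of the eight-membered enol ether may be slow, so that oligomerisation, catalyst trapping on the vinyl ether or Claisen rearrangement of 14 competes. Fallback, from 13 to 15: formylation (acetic formic anhydride, pyridine) gives the formate F4, which is cyclised by olefinic-ester metathesis with the reduced titanium ethylidene reagent (TiCl4, Zn, PbCl2, TMEDA, CH3CHBr2, THF), turning the formyl C=O and the vinyl group directly into the ring enol ether 15.

3. Step 8. Ligand control at the new carbinol centre may be insufficient for the hindered Z-iodoalkene, giving a mixture of C2 epimers. Fallback, from 10 to 13: iodine–lithium exchange (t-BuLi, Et2O, −78 °C) and addition to 11 gives 13 together with its carbinol epimer F5; the mixture is oxidised with Dess–Martin periodinane to the cross-conjugated dienone F6, and reduction with catecholborane and 2-methyl-CBS-oxazaborolidine of the handedness that delivers the (R)-carbinol (the Z-alkenyl arm as the large group) should return 13.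

**Further compounds**

F1 | step 11 | methyl carbonate of 13 | C/C=C(\C)[C@@H](OC(=O)OC)/C(C)=C\[C@H]1CC[C@H](O[Si](C)(C)C(C)(C)C)[C@H](C)[C@H]1C=C
F2 | step 11 | primary alcohol from hydroboration of F1 (2-hydroxyethyl on ring B) | C/C=C(\C)[C@@H](OC(=O)OC)/C(C)=C\[C@H]1CC[C@H](O[Si](C)(C)C(C)(C)C)[C@H](C)[C@H]1CCO
F3 | step 11 | aldehyde from F2 (2-oxoethyl on ring B) | C/C=C(\C)[C@@H](OC(=O)OC)/C(C)=C\[C@H]1CC[C@H](O[Si](C)(C)C(C)(C)C)[C@H](C)[C@H]1CC=O
F4 | step 10 | formate of 13 | C/C=C(\C)[C@@H](OC=O)/C(C)=C\[C@H]1CC[C@H](O[Si](C)(C)C(C)(C)C)[C@H](C)[C@H]1C=C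
F5 | step 8 | (4S)-carbinol epimer of 13 | C/C=C(\C)[C@H](O)/C(C)=C\[C@H]1CC[C@H](O[Si](C)(C)C(C)(C)C)[C@H](C)[C@H]1C=C
F6 | step 8 | (2E,5Z)-dienone from 13 and F5 | C/C=C(\C)C(=O)/C(C)=C\[C@H]1CC[C@H](O[Si](C)(C)C(C)(C)C)[C@H](C)[C@H]1C=C
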